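Ring B (the dihydrofuran) is disconnected at C2–C3 and O1–C2, which leads back to 4-hydroxybenzaldehyde and a 2-hydroxydeoxybenzoin brominated at the future C5. Three features are exploited: C3 is the acidic α-carbon of the aroyl ketone, the C2 aryl ring (ring C) has a free para-hydroxyl so that C2 can pass through a p-quinone methide, and O1 sits on benzo ring A ortho to C3a. A single catalytic condensation/oxa-1,6-addition cascade should therefore forge both bonds, close ring B and set the trans-(2S,3S) centres. The precursor carries benzyl ethers on the aroyl ring; the C5 bromide later accepts the side chain by Heck coupling before one global hydrogenation.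

Key step: step 5

Assumption: the sense of induction of the cinchona squaramide cannot be assigned in advance; the quinine-derived catalyst is written, and its quinidine-derived pseudo-enantiomer takes its place if the (2R,3R) series is favoured.

Step 1
Reactants: 1 2-hydroxyphenylacetic acid
Product: 2 (5-bromo-2-hydroxyphenyl)acetic acid
Conditions: NBS (1.0 equiv), MeCN, 0 °C → rt
Reagents that add atoms: N-bromosuccinimide, O=C1CCC(=O)N1Br
Why: Electrophilic aromatic bromination of a phenol, which in acetonitrile should go to the open position para to the hydroxyl (the future C5), one ortho position being blocked by the acetic acid side chain.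

Step 2
Reactants: 2 (5-bromo-2-hydroxyphenyl)acetic acid
Product: 4 2-(5-bromo-2-hydroxyphenyl)-N-methoxy-N-methylacetamide, via acyl imidazole 3 (not isolated)
Conditions: CDI (1.05 equiv), THF, rt; then MeNH(OMe)·HCl, rt
Reagents that add atoms: N,O-dimethylhydroxylamine hydrochloride, CNOC.Cl
Why: Weinreb amide formation through the acyl imidazole, in which the phenol can stay free because acyl transfer to phenolic oxygen is reversed by the amine nucleophile.

Step 3
Reactants: 5 4-bromoresorcinol
Product: 6 2,4-bis(benzyloxy)-1-bromobenzene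
Conditions: BnBr (2.2 equiv), K2CO3, acetone, reflux
Reagents that add atoms: benzyl bromide, BrCc1ccccc1
Why: Williamson etherification of both phenols, which leaves the aryl bromide untouched.

Step 4
Reactants: 4 2-(5-bromo-2-hydroxyphenyl)-N-methoxy-N-methylacetamide, 6 2,4-bis(benzyloxy)-1-bromobenzene
Product: 8 1-[2,4-bis(benzyloxy)phenyl]-2-(5-bromo-2-hydroxyphenyl)ethan-1-one, via arylmagnesium bromide 7 (not isolated)
Conditions: 6, Mg turnings, THF, 45 °C (gives 7); separately 4, i-PrMgCl (1.0 equiv), THF, −20 °C; then 7 (1.5 equiv), −20 °C → rt; aq NH4Cl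
Reagents that add atoms: none
Why: Weinreb ketone synthesis in which the phenol is first masked as its magnesium phenoxide by the sacrificial Grignard base, so that 7 adds once to the amide while the C–Br bond stays inert, and the hydroxy ketone is set free only at the near-neutral quench, with no acid or fluoride step that could dehydrate it to a benzofuran.

Step 5
Reactants: 8 1-[2,4-bis(benzyloxy)phenyl]-2-(5-bromo-2-hydroxyphenyl)ethan-1-one, 9 4-hydroxybenzaldehyde
Product: 12 [2,4-bis(benzyloxy)phenyl][(2S,3S)-5-bromo-2-(4-hydroxyphenyl)-2,3-dihydro-1-benzofuran-3-yl]methanone, via Mannich adduct 10 (not isolated), via p-quinone methide 11 (not isolated)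
Conditions: 9 (1.3 equiv), quinine-derived squaramide with a 3,5-bis(trifluoromethyl)phenyl arm (10 mol %), pyrrolidine (10 mol %), PhCO2H (10 mol %), 4 Å MS, CH2Cl2, 25 °C
Reagents that add atoms: none
Why: Proposed new method: pyrrolidinium benzoate converts aldehyde 9 into an iminium ion that is attacked by the enol of ketone 8 at its methylene carbon (new C2–C3 bond, Mannich adduct 10), and loss of pyrrolidine pushed by the free para-hydroxyl gives p-quinone methide 11, whose exocyclic methide carbon is then attacked by the ortho phenol (new O1–C2 bond) with rearomatisation of ring C. The closest known reactions are amine-mediated Knoevenagel condensations of deoxybenzoins with aryl aldehydes, amine–squaramide-catalysed oxa-1,6-additions to p-quinone methides generated in situ, and base-mediated [4+1] annulations that deliver trans-2,3-dihydrobenzofurans; what is new is their merger in one enantioselective operation starting from an aldehyde. Ring B closes in a 5-exo-trig mode, because the C=C bond attacked in 11 lies outside the forming ring, whereas closure onto the tautomeric enone would be a disfavoured 5-endo-trig process. C2 is set by the catalyst, whose squaramide N–H bonds hold the quinone methide carbonyl while its quinuclidine nitrogen hydrogen-bonds the attacking phenol, so that one face of the methide carbon is offered to O1; C3, epimerisable α to the ketone, is not set kinetically but should settle trans to the C2 aryl group, which corresponds to 3S once C2 is S. The step needs O1 to be the only oxygen nucleophile and needs the hydroxy ketone not to cyclodehydrate to a 2-arylbenzofuran: the first is secured by the benzyl ethers on both hydroxyls of the aroyl ring (a free ortho hydroxyl there would close a six-membered ring instead), the second by the non-acidic medium at room temperature.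

Step 6
Reactants: 12 [2,4-bis(benzyloxy)phenyl][(2S,3S)-5-bromo-2-(4-hydroxyphenyl)-2,3-dihydro-1-benzofuran-3-yl]methanone
Product: 13 [2,4-bis(benzyloxy)phenyl]{(2S,3S)-2-[4-(benzyloxy)phenyl]-5-bromo-2,3-dihydro-1-benzofuran-3-yl}methanone
Conditions: BnOH, PPh3, DIAD, THF, 0 °C → rt
Reagents that add atoms: benzyl alcohol, OCc1ccccc1
Why: Mitsunobu etherification of the ring C phenol, chosen because it needs no added base; capping this hydroxyl closes the quinone methide pathway, the only stereoelectronically open way for the C2–O1 bond to ionise in later steps, and neither C2 nor C3 takes part.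

Step 7
Reactants: 14 2,4-dihydroxyacetophenone
Product: 15 1-[2,4-bis(benzyloxy)phenyl]ethan-1-one
Conditions: BnBr (2.3 equiv), K2CO3, DMF, 80 °C
Reagents that add atoms: benzyl bromide, BrCc1ccccc1
Why: Williamson etherification, with heating in DMF so that the hydroxyl hydrogen-bonded to the ketone is alkylated as well.

Step 8
Reactants: 15 1-[2,4-bis(benzyloxy)phenyl]ethan-1-one
Product: 17 1-[2,4-bis(benzyloxy)phenyl]prop-2-en-1-one, via Mannich base 16 (not isolated)
Conditions: (CH2O)n, i-Pr2NH·CF3CO2H, CF3CO2H (cat.), THF, reflux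
Reagents that add atoms: paraformaldehyde (as formaldehyde), C=O
Why: Mannich-type α-methylenation of a methyl ketone, in which the β-amino ketone loses the hindered amine under the reaction conditions to give the aryl vinyl ketone, which is used promptly.

Step 9
Reactants: 13 [2,4-bis(benzyloxy)phenyl]{(2S,3S)-2-[4-(benzyloxy)phenyl]-5-bromo-2,3-dihydro-1-benzofuran-3-yl}methanone, 17 1-[2,4-bis(benzyloxy)phenyl]prop-2-en-1-one
Product: 18 (2E)-1-[2,4-bis(benzyloxy)phenyl]-3-{(2S,3S)-3-[2,4-bis(benzyloxy)benzoyl]-2-[4-(benzyloxy)phenyl]-2,3-dihydro-1-benzofuran-5-yl}prop-2-en-1-one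
Conditions: Pd[P(t-Bu)3]2 (5 mol %), Cy2NMe, 1,4-dioxane, 25–40 °C
Reagents that add atoms: none
Why: Mizoroki–Heck reaction in which the bulky electron-rich phosphine lets the electron-rich C5–Br bond undergo oxidative addition near room temperature, syn insertion into the terminal carbon of the vinyl ketone and syn β-hydride elimination give the E-enone, and the hindered amine base is too weak to enolise C3 or open ring B.

Step 10
Reactants: 18 (2E)-1-[2,4-bis(benzyloxy)phenyl]-3-{(2S,3S)-3-[2,4-bis(benzyloxy)benzoyl]-2-[4-(benzyloxy)phenyl]-2,3-dihydro-1-benzofuran-5-yl}prop-2-en-1-one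
Product: 19 1-(2,4-dihydroxyphenyl)-3-[(2S,3S)-3-(2,4-dihydroxybenzoyl)-2-(4-hydroxyphenyl)-2,3-dihydro-1-benzofuran-5-yl]propan-1-one
Conditions: H2 (1 atm), 10% Pd/C, EtOAc/MeOH, rt
Reagents that add atoms: none
Why: Neutral heterogeneous hydrogenation should saturate the enone C=C and cleave the five aryl benzyl ethers by hydrogenolysis, while the hydrogen-bonded electron-rich aryl ketones and the hindered secondary C2–O1 ether of ring B react more slowly, so the reaction is stopped at the calculated hydrogen uptake and C2 and C3 are not involved.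

Compound list
1 | 2-hydroxyphenylacetic acid | OC(=O)Cc1ccccc1O | starting material
2 | (5-bromo-2-hydroxyphenyl)acetic acid | OC(=O)Cc1cc(Br)ccc1O | intermediate
3 | 2-(5-bromo-2-hydroxyphenyl)-1-(1H-imidazol-1-yl)ethan-1-one | O=C(Cc1cc(Br)ccc1O)n1ccnc1 | intermediate
4 | 2-(5-bromo-2-hydroxyphenyl)-N-methoxy-N-methylacetamide | CON(C)C(=O)Cc1cc(Br)ccc1O | intermediate
5 | 4-bromoresorcinol (4-bromobenzene-1,3-diol) | Oc1ccc(Br)c(O)c1 | starting material
6 | 2,4-bis(benzyloxy)-1-bromobenzene | Brc1ccc(OCc2ccccc2)cc1OCc1ccccc1 | intermediate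
7 | [2,4-bis(benzyloxy)phenyl]magnesium bromide | Br[Mg]c1ccc(OCc2ccccc2)cc1OCc1ccccc1 | intermediate
8 | 1-[2,4-bis(benzyloxy)phenyl]-2-(5-bromo-2-hydroxyphenyl)ethan-1-one | O=C(Cc1cc(Br)ccc1O)c1ccc(OCc2ccccc2)cc1OCc1ccccc1 | intermediate
9 | 4-hydroxybenzaldehyde | O=Cc1ccc(O)cc1 | starting material
10 | 1-[2,4-bis(benzyloxy)phenyl]-2-(5-bromo-2-hydroxyphenyl)-3-(4-hydroxyphenyl)-3-(pyrrolidin-1-yl)propan-1-one (mixture of stereoisomers) | O=C(C(c1cc(Br)ccc1O)C(c1ccc(O)cc1)N1CCCC1)c1ccc(OCc2ccccc2)cc1OCc1ccccc1 | intermediate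
11 | 4-{3-[2,4-bis(benzyloxy)phenyl]-2-(5-bromo-2-hydroxyphenyl)-3-oxopropylidene}cyclohexa-2,5-dien-1-one (C3 labile) | O=C1C=CC(=CC(c2cc(Br)ccc2O)C(=O)c2ccc(OCc3ccccc3)cc2OCc2ccccc2)C=C1 | intermediate
12 | [2,4-bis(benzyloxy)phenyl][(2S,3S)-5-bromo-2-(4-hydroxyphenyl)-2,3-dihydro-1-benzofuran-3-yl]methanone | Brc1ccc2c(c1)[C@H](C(=O)c1ccc(OCc3ccccc3)cc1OCc1ccccc1)[C@@H](c1ccc(O)cc1)O2 | intermediate
13 | [2,4-bis(benzyloxy)phenyl]{(2S,3S)-2-[4-(benzyloxy)phenyl]-5-bromo-2,3-dihydro-1-benzofuran-3-yl}methanone | Brc1ccc2c(c1)[C@H](C(=O)c1ccc(OCc3ccccc3)cc1OCc1ccccc1)[C@@H](c1ccc(OCc3ccccc3)cc1)O2 | intermediate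
14 | 2,4-dihydroxyacetophenone | CC(=O)c1ccc(O)cc1O | starting material
15 | 1-[2,4-bis(benzyloxy)phenyl]ethan-1-one | CC(=O)c1ccc(OCc2ccccc2)cc1OCc1ccccc1 | intermediate
16 | 1-[2,4-bis(benzyloxy)phenyl]-3-[di(propan-2-yl)amino]propan-1-one | CC(C)N(CCC(=O)c1ccc(OCc2ccccc2)cc1OCc1ccccc1)C(C)C | intermediate
17 | 1-[2,4-bis(benzyloxy)phenyl]prop-2-en-1-one | C=CC(=O)c1ccc(OCc2ccccc2)cc1OCc1ccccc1 | intermediate
18 | (2E)-1-[2,4-bis(benzyloxy)phenyl]-3-{(2S,3S)-3-[2,4-bis(benzyloxy)benzoyl]-2-[4-(benzyloxy)phenyl]-2,3-dihydro-1-benzofuran-5-yl}prop-2-en-1-one | O=C(/C=C/c1ccc2c(c1)[C@H](C(=O)c1ccc(OCc3ccccc3)cc1OCc1ccccc1)[C@@H](c1ccc(OCc3ccccc3)cc1)O2)c1ccc(OCc2ccccc2)cc1OCc1ccccc1 | intermediate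
19 | 1-(2,4-dihydroxyphenyl)-3-[(2S,3S)-3-(2,4-dihydroxybenzoyl)-2-(4-hydroxyphenyl)-2,3-dihydro-1-benzofuran-5-yl]propan-1-one | O=C(CCc1ccc2c(c1)[C@H](C(=O)c1ccc(O)cc1O)[C@@H](c1ccc(O)cc1)O2)c1ccc(O)cc1O | target

Total step count: 10. Longest linear sequence: 7 steps (steps 1, 2, 4, 5, 6, 9 and 10).

Steps most likely to fail

Step 5. Several processes can defeat the cascade:
- Condensation at the weakly acidic methylene of 8 with an electron-rich aldehyde may be too slow at room temperature.
- Ring closure may proceed through an uncatalysed or achiral-amine pathway and give racemic material.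
- The enantiomeric purity may erode by retro-oxa-1,6-addition through the quinone methide.
- The hydroxy ketone may cyclodehydrate.

The fallback uses known chemistry only, sets out from acid 2 and returns at ketone 13. Fischer esterification (MeOH, H2SO4) gives methyl (5-bromo-2-hydroxyphenyl)acetate F1. O-Alkylation with 4-(benzyloxy)benzyl chloride (K2CO3, DMF) gives methyl (2-{[4-(benzyloxy)benzyl]oxy}-5-bromophenyl)acetate F2. Diazo transfer with 4-acetamidobenzenesulfonyl azide and DBU in MeCN gives methyl (2-{[4-(benzyloxy)benzyl]oxy}-5-bromophenyl)(diazo)acetate F3. Enantioselective intramolecular carbene C–H insertion into the benzylic O–CH2 group follows, with dirhodium tetrakis[N-phthaloyl-(R)-tert-leucinate], Rh2(R-PTTL)4, or its enantiomer, whichever delivers 2S. It should give the cis ester methyl (2S,3R)-2-[4-(benzyloxy)phenyl]-5-bromo-2,3-dihydro-1-benzofuran-3-carboxylate F4. NaOMe in MeOH should epimerise C3 to the trans ester methyl (2S,3S)-2-[4-(benzyloxy)phenyl]-5-bromo-2,3-dihydro-1-benzofuran-3-carboxylate F5. MeNH(OMe)·HCl with i-PrMgCl (THF, −20 °C) converts it into (2S,3S)-2-[4-(benzyloxy)phenyl]-5-bromo-N-methoxy-N-methyl-2,3-dihydro-1-benzofuran-3-carboxamide F6. Addition of Grignard reagent 7 then gives 13.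

Step 9. The vinyl ketone may polymerise or be consumed by amine- or phosphine-induced oligomerisation before the electron-rich C5–Br bond undergoes oxidative addition. Warming to force the coupling may start base-mediated erosion at C3. A partial reductive Heck outcome would be harmless, since it converges in step 10.

The fallback sets out from bromide 13 and returns at target 19. Grignard reagent 7 (from 6 as in step 4) is added to acrolein (THF, −78 °C) to give the stable allylic alcohol 1-[2,4-bis(benzyloxy)phenyl]prop-2-en-1-ol F7. Heck arylation of it with 13 under phase-transfer conditions (Pd(OAc)2, n-Bu4NCl, NaHCO3, DMF, 60–80 °C), followed by enol–keto tautomerism, should give the saturated ketone 1-[2,4-bis(benzyloxy)phenyl]-3-{(2S,3S)-3-[2,4-bis(benzyloxy)benzoyl]-2-[4-(benzyloxy)phenyl]-2,3-dihydro-1-benzofuran-5-yl}propan-1-one F8. The conditions of step 10 then only have to remove the benzyl groups to reach 19.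

Step 10. Over-reduction is the danger: hydrogenolysis of the benzylic C2–O1 bond of ring B, or reduction of an aryl ketone, before the last benzyl ether has gone.

The fallback sets out from enone 18 and returns at target 19. BCl3 with pentamethylbenzene (CH2Cl2, −78 °C) removes the five benzyl groups without hydrogen and should give (2E)-1-(2,4-dihydroxyphenyl)-3-[(2S,3S)-3-(2,4-dihydroxybenzoyl)-2-(4-hydroxyphenyl)-2,3-dihydro-1-benzofuran-5-yl]prop-2-en-1-one F9. Homogeneous hydrogenation with RhCl(PPh3)3 (H2, THF/EtOH, rt) then reduces only the alkene and gives 19.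

Further compounds
F1 | step 5 | methyl (5-bromo-2-hydroxyphenyl)acetate | COC(=O)Cc1cc(Br)ccc1O
F2 | step 5 | methyl (2-{[4-(benzyloxy)benzyl]oxy}-5-bromophenyl)acetate | COC(=O)Cc1cc(Br)ccc1OCc1ccc(OCc2ccccc2)cc1
F3 | step 5 | methyl (2-{[4-(benzyloxy)benzyl]oxy}-5-bromophenyl)(diazo)acetate | COC(=O)C(=[N+]=[N-])c1cc(Br)ccc1OCc1ccc(OCc2ccccc2)cc1
F4 | step 5 | methyl (2S,3R)-2-[4-(benzyloxy)phenyl]-5-bromo-2,3-dihydro-1-benzofuran-3-carboxylate | Brc1ccc2c(c1)[C@@H](C(=O)OC)[C@@H](c1ccc(OCc3ccccc3)cc1)O2
F5 | step 5 | methyl (2S,3S)-2-[4-(benzyloxy)phenyl]-5-bromo-2,3-dihydro-1-benzofuran-3-carboxylate | Brc1ccc2c(c1)[C@H](C(=O)OC)[C@@H](c1ccc(OCc3ccccc3)cc1)O2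
F6 | step 5 | (2S,3S)-2-[4-(benzyloxy)phenyl]-5-bromo-N-methoxy-N-methyl-2,3-dihydro-1-benzofuran-3-carboxamide | Brc1ccc2c(c1)[C@H](C(=O)N(C)OC)[C@@H](c1ccc(OCc3ccccc3)cc1)O2
F7 | step 9 | 1-[2,4-bis(benzyloxy)phenyl]prop-2-en-1-ol (racemic) | C=CC(O)c1ccc(OCc2ccccc2)cc1OCc1ccccc1
F8 | step 9 | 1-[2,4-bis(benzyloxy)phenyl]-3-{(2S,3S)-3-[2,4-bis(benzyloxy)benzoyl]-2-[4-(benzyloxy)phenyl]-2,3-dihydro-1-benzofuran-5-yl}propan-1-one | O=C(CCc1ccc2c(c1)[C@H](C(=O)c1ccc(OCc3ccccc3)cc1OCc1ccccc1)[C@@H](c1ccc(OCc3ccccc3)cc1)O2)c1ccc(OCc2ccccc2)cc1OCc1ccccc1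
F9 | step 10 | (2E)-1-(2,4-dihydroxyphenyl)-3-[(2S,3S)-3-(2,4-dihydroxybenzoyl)-2-(4-hydroxyphenyl)-2,3-dihydro-1-benzofuran-5-yl]prop-2-en-1-one | O=C(/C=C/c1ccc2c(c1)[C@H](C(=O)c1ccc(O)cc1O)[C@@H](c1ccc(O)cc1)O2)c1ccc(O)cc1O
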